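**Retrosynthetic overview**

1. Prokinawan ⇐ its 3',4'-bis-TBS ether (buffered fluoride desilylation, last step).
2. Rings C and A are closed in one operation, in that order, from an open-chain (S)-δ-hydroxy triketo tert-butyl ester: acid cyclodehydration forms O1–C8a (ring C), then thermal loss of t-BuOH gives an acylketene that forms C4a–C5 (ring A) by 6π-electrocyclisation. Ring B is bought (protocatechualdehyde).
3. Open chain ⇐ polyanion of a 2-alkyl-3,5-dioxohexanoate + (S)-β-silyloxy thioester (Claisen acylation, C4–C4a).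
4. Thioester ⇐ bis-TBS protocatechualdehyde + thioacetate silyl ketene acetal (catalytic asymmetric Mukaiyama aldol sets C2). Diketo ester ⇐ tert-butyl acetoacetate + (E)-8-bromo-2,6-dimethyloct-6-en-2-ol (from geranyl acetate) + an acetyl donor.

Assumption: enolate and alkoxide forms of a numbered compound that are made and consumed in the same flask are treated as that compound and get no number of their own.
Assumption: the configuration at the enolisable α-carbon of keto esters 11 to 16 is immaterial (it becomes aromatic C6) and is left undefined.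

**Route**

Step 1
Reactants: 1 3,4-dihydroxybenzaldehyde
Product: 2 3,4-bis[(tert-butyldimethylsilyl)oxy]benzaldehyde
Conditions: TBSCl (2.3 equiv), imidazole (5 equiv), DMF, 25 °C
Reagents that add atoms: tert-butyldimethylsilyl chloride (TBSCl), CC(C)(C)[Si](C)(C)Cl
Why: Standard silyl ether formation on both phenols masks the acidic catechol for the Lewis-acid and enolate chemistry that follows.

Step 2
Reactants: 2 3,4-bis[(tert-butyldimethylsilyl)oxy]benzaldehyde; 3 1-(tert-butylsulfanyl)-1-[(trimethylsilyl)oxy]ethene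
Product: 4 S-tert-butyl (3S)-3-{3,4-bis[(tert-butyldimethylsilyl)oxy]phenyl}-3-[(trimethylsilyl)oxy]propanethioate
Conditions: Ti(OiPr)4/BINOL (1:1, 20 mol%; the BINOL antipode that gives Si-face addition), 4 Å MS, Et2O, −20 °C; pH 7 work-up, Et3N-deactivated silica
Reagents that add atoms: none
Why: Catalytic asymmetric Mukaiyama aldol addition with silyl transfer, in which the BINOL–titanium Lewis acid directs the thioketene acetal to the Si face of the aldehyde and so sets the carbinol carbon (later C2) as S (≥90% ee expected, to be checked as the Mosher ester).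

Step 3
Reactants: 5 geranyl acetate [(2E)-3,7-dimethylocta-2,6-dien-1-yl acetate]
Product: 8 (2E)-3,7-dimethyloct-2-ene-1,7-diol, via organomercurial 6 (not isolated), via hydroxy acetate 7 (not isolated)
Conditions: Hg(OAc)2 (1.0 equiv), THF/H2O 1:1, 25 °C; then NaBH4, 3 M NaOH, 0 → 25 °C
Reagents that add atoms: water, O
Why: Markovnikov oxymercuration–demercuration picks the distal 6,7-alkene because the 2,3-alkene is deactivated by the allylic acetate, and the NaOH of the demercuration saponifies the acetate while the E-alkene is untouched.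

Step 4
Reactants: 8 (2E)-3,7-dimethyloct-2-ene-1,7-diol
Product: 9 (6E)-8-bromo-2,6-dimethyloct-6-en-2-ol
Conditions: CBr4 (1.1 equiv), PPh3 (1.1 equiv), CH2Cl2, −20 → 0 °C; used crude
Reagents that add atoms: carbon tetrabromide, BrC(Br)(Br)Br
Why: Appel reaction, in which the primary allylic alcohol is displaced by SN2 far faster than the hindered tertiary alcohol reacts, so the E-allylic bromide forms selectively.

Step 5
Reactants: 9 (6E)-8-bromo-2,6-dimethyloct-6-en-2-ol; 10 tert-butyl acetoacetate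
Product: 11 tert-butyl (4E)-2-acetyl-9-hydroxy-5,9-dimethyldec-4-enoate
Conditions: 10 (1.5 equiv), NaH (1.4 equiv), THF, 0 °C; then 9, 0 → 25 °C
Reagents that add atoms: none
Why: Acetoacetic ester alkylation, in which the soft sodium enolate attacks the primary allylic bromide by SN2 at carbon with the E geometry kept, excess keto ester suppresses dialkylation and the weakly basic enolate leaves the tertiary alcohol alone.

Step 6
Reactants: 11 tert-butyl (4E)-2-acetyl-9-hydroxy-5,9-dimethyldec-4-enoate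
Product: 12 tert-butyl (4E)-9-hydroxy-5,9-dimethyl-2-(3-oxobutanoyl)dec-4-enoate
Conditions: LiN(iPr)2 (3.2 equiv), THF, −78 → 0 °C; MeC(O)N(OMe)Me (1.2 equiv), −78 → 0 °C; 1 M HCl
Reagents that add atoms: N-methoxy-N-methylacetamide, CC(=O)N(C)OC
Why: Huckin–Weiler dianion chemistry, in which the alkoxide–dianion reacts at its γ-carbon and the stable Weinreb chelate stops the reaction at mono-acylation to give the 3,5-diketo ester.

Step 7
Reactants: 12 tert-butyl (4E)-9-hydroxy-5,9-dimethyl-2-(3-oxobutanoyl)dec-4-enoate; 4 S-tert-butyl (3S)-3-{3,4-bis[(tert-butyldimethylsilyl)oxy]phenyl}-3-[(trimethylsilyl)oxy]propanethioate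
Product: 14 tert-butyl (4E)-2-{(7S)-7-[3,4-bis(tert-butyldimethylsilyloxy)phenyl]-7-hydroxy-3,5-dioxoheptanoyl}-9-hydroxy-5,9-dimethyldec-4-enoate, via TMS ether 13 (not isolated)
Conditions: 12 (1.6 equiv, excess recovered), LiN(iPr)2 (6.6 equiv), THF, −78 → 0 °C; then 4, −78 → −20 °C; 1 M HCl, THF, 0 °C (also cleaves the TMS ether); short silica plug
Reagents that add atoms: none
Why: Harris-type Claisen acylation of a β-polyketone polyanion, which reacts at its terminal (last-formed, most nucleophilic) carbon with the thioester, while no bond at the carbinol stereocentre is made or broken.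

Step 8
Reactants: 14 tert-butyl (4E)-2-{(7S)-7-[3,4-bis(tert-butyldimethylsilyloxy)phenyl]-7-hydroxy-3,5-dioxoheptanoyl}-9-hydroxy-5,9-dimethyldec-4-enoate
Product: 17 (2S)-2-{3,4-bis[(tert-butyldimethylsilyl)oxy]phenyl}-5,7-dihydroxy-6-[(2E)-7-hydroxy-3,7-dimethyloct-2-en-1-yl]-2,3-dihydro-4H-chromen-4-one, via dihydropyranone 15 (not isolated), via acylketene 16 (not isolated)
Conditions: TFA (10 mol%), PhMe (5 mM), 25 °C, 1 h; then 2,6-di-tert-butylpyridine (15 mol%), 110 °C, Dean–Stark, N2 sweep, 3 h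
Reagents that add atoms: none
Why: Proposed new method: at 25 °C catalytic TFA makes the (S)-carbinol oxygen add to the δ-ketone (future C8a) and lose water to give 2,3-dihydro-4H-pyran-4-one 15 (ring C; the known acid cyclodehydration of δ-hydroxy-β-diketones), which fixes O1 on C8a before ring A exists and so decides 6- over 8-substitution; at 110 °C the α-substituted tert-butyl β-keto ester expels tert-butanol to give acylketene 16 (known thermolysis of tert-butyl acetoacetates), whose dienol tautomer is a dienylketene that closes by 6π-electrocyclisation (the last step of the Danheiser benzannulation, equivalently C-acylation of the pyranone enol-ether carbon) and tautomerises to the phloroglucinol ring A; O-acylation is impossible because the only oxygen in reach is the ring ether, and no base is present, so C2 from step 2 is carried through unchanged.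

Step 9
Reactants: 17 (2S)-2-{3,4-bis[(tert-butyldimethylsilyl)oxy]phenyl}-5,7-dihydroxy-6-[(2E)-7-hydroxy-3,7-dimethyloct-2-en-1-yl]-2,3-dihydro-4H-chromen-4-one
Product: 18 Prokinawan [(2S)-2-(3,4-dihydroxyphenyl)-5,7-dihydroxy-6-[(2E)-7-hydroxy-3,7-dimethyloct-2-en-1-yl]-2,3-dihydro-4H-chromen-4-one]
Conditions: Bu4NF (2.2 equiv), AcOH (2.5 equiv), THF, 0 °C
Reagents that add atoms: none
Why: Fluoride cleavage of the two aryl silyl ethers, with AcOH buffering so that the 5-hydroxyflavanone never sees free phenoxide base, does not ring-open and keeps C2 as S, while the tertiary alcohol and the alkene are inert.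

**Compound list**

1 | 3,4-dihydroxybenzaldehyde | O=Cc1ccc(O)c(O)c1 | starting material
2 | 3,4-bis[(tert-butyldimethylsilyl)oxy]benzaldehyde | O=Cc1ccc(O[Si](C)(C)C(C)(C)C)c(O[Si](C)(C)C(C)(C)C)c1 | intermediate
3 | 1-(tert-butylsulfanyl)-1-[(trimethylsilyl)oxy]ethene | C=C(O[Si](C)(C)C)SC(C)(C)C | starting material
4 | S-tert-butyl (3S)-3-{3,4-bis[(tert-butyldimethylsilyl)oxy]phenyl}-3-[(trimethylsilyl)oxy]propanethioate | CC(C)(C)SC(=O)C[C@H](O[Si](C)(C)C)c1ccc(O[Si](C)(C)C(C)(C)C)c(O[Si](C)(C)C(C)(C)C)c1 | intermediate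
5 | geranyl acetate, (2E)-3,7-dimethylocta-2,6-dien-1-yl acetate | CC(=O)OC/C=C(\C)CCC=C(C)C | starting material
6 | (2E)-6-(acetoxymercurio)-7-hydroxy-3,7-dimethyloct-2-en-1-yl acetate (racemic at C6) | CC(=O)OC/C=C(\C)CCC([Hg]OC(C)=O)C(C)(C)O | intermediate
7 | (2E)-7-hydroxy-3,7-dimethyloct-2-en-1-yl acetate | CC(=O)OC/C=C(\C)CCCC(C)(C)O | intermediate
8 | (2E)-3,7-dimethyloct-2-ene-1,7-diol | OC/C=C(\C)CCCC(C)(C)O | intermediate
9 | (6E)-8-bromo-2,6-dimethyloct-6-en-2-ol | BrC/C=C(\C)CCCC(C)(C)O | intermediate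
10 | tert-butyl acetoacetate (tert-butyl 3-oxobutanoate) | CC(=O)CC(=O)OC(C)(C)C | starting material
11 | tert-butyl (4E)-2-acetyl-9-hydroxy-5,9-dimethyldec-4-enoate (C2 undefined) | CC(=O)C(C/C=C(\C)CCCC(C)(C)O)C(=O)OC(C)(C)C | intermediate
12 | tert-butyl (4E)-9-hydroxy-5,9-dimethyl-2-(3-oxobutanoyl)dec-4-enoate (C2 undefined) | CC(=O)CC(=O)C(C/C=C(\C)CCCC(C)(C)O)C(=O)OC(C)(C)C | intermediate
13 | tert-butyl (4E)-2-{(7S)-7-[3,4-bis(tert-butyldimethylsilyloxy)phenyl]-3,5-dioxo-7-[(trimethylsilyl)oxy]heptanoyl}-9-hydroxy-5,9-dimethyldec-4-enoate | CC(C)(C)OC(=O)C(C/C=C(\C)CCCC(C)(C)O)C(=O)CC(=O)CC(=O)C[C@H](O[Si](C)(C)C)c1ccc(O[Si](C)(C)C(C)(C)C)c(O[Si](C)(C)C(C)(C)C)c1 | intermediate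
14 | tert-butyl (4E)-2-{(7S)-7-[3,4-bis(tert-butyldimethylsilyloxy)phenyl]-7-hydroxy-3,5-dioxoheptanoyl}-9-hydroxy-5,9-dimethyldec-4-enoate | CC(C)(C)OC(=O)C(C/C=C(\C)CCCC(C)(C)O)C(=O)CC(=O)CC(=O)C[C@H](O)c1ccc(O[Si](C)(C)C(C)(C)C)c(O[Si](C)(C)C(C)(C)C)c1 | intermediate
15 | tert-butyl (4E)-2-{[(2S)-2-[3,4-bis(tert-butyldimethylsilyloxy)phenyl]-4-oxo-3,4-dihydro-2H-pyran-6-yl]acetyl}-9-hydroxy-5,9-dimethyldec-4-enoate | CC(C)(C)OC(=O)C(C/C=C(\C)CCCC(C)(C)O)C(=O)CC1=CC(=O)C[C@@H](c2ccc(O[Si](C)(C)C(C)(C)C)c(O[Si](C)(C)C(C)(C)C)c2)O1 | intermediate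
16 | (2S)-2-[3,4-bis(tert-butyldimethylsilyloxy)phenyl]-6-{3-[(2E)-7-hydroxy-3,7-dimethyloct-2-en-1-yl]-2,4-dioxobut-3-en-1-yl}-2,3-dihydro-4H-pyran-4-one (acylketene) | O=C=C(C/C=C(\C)CCCC(C)(C)O)C(=O)CC1=CC(=O)C[C@@H](c2ccc(O[Si](C)(C)C(C)(C)C)c(O[Si](C)(C)C(C)(C)C)c2)O1 | intermediate
17 | (2S)-2-{3,4-bis[(tert-butyldimethylsilyl)oxy]phenyl}-5,7-dihydroxy-6-[(2E)-7-hydroxy-3,7-dimethyloct-2-en-1-yl]-2,3-dihydro-4H-chromen-4-one | C/C(=C\Cc1c(O)cc2c(c1O)C(=O)C[C@@H](c1ccc(O[Si](C)(C)C(C)(C)C)c(O[Si](C)(C)C(C)(C)C)c1)O2)CCCC(C)(C)O | intermediate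
18 | Prokinawan, (2S)-2-(3,4-dihydroxyphenyl)-5,7-dihydroxy-6-[(2E)-7-hydroxy-3,7-dimethyloct-2-en-1-yl]-2,3-dihydro-4H-chromen-4-one | C/C(=C\Cc1c(O)cc2c(c1O)C(=O)C[C@@H](c1ccc(O)c(O)c1)O2)CCCC(C)(C)O | target

**Step count and risk**

Total steps: 9. Longest linear sequence: 7 steps (5 → 8 → 9 → 11 → 12 → 14 → 17 → 18; steps 3 to 9). The aldehyde branch (steps 1 and 2) joins at step 7.

The three steps most likely to fail:

Step 8 (the double ring closure). The risks are ketene formation before ring C is closed, acid-induced loss of isobutene followed by decarboxylation, and a slow electrocyclisation. The fallback sets out from 14 and comes back at 17. Only the acid stage is run (TFA cat., PhMe, 25 °C) and dihydropyranone 15, which is already in the list, is isolated, so the fallback makes none F0. Ring A is then closed by an anionic Dieckmann-type Claisen condensation instead of through the ketene: LiN(SiMe3)2 (3.3 equiv), THF, −78 → 0 °C, deprotonates the CH2 between the pyranone and the ketone, and the α-carbon of the extended enolate (C4a) attacks the tert-butyl ester. A cold AcOH quench limits base contact so that C2 is kept.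

Step 7 (polyanion Claisen). The risks are proton transfer or enolisation of thioester 4 with loss of the silyloxy group, and a low yield based on 12. The fallback sets out from 12 and aldehyde 2 and comes back at 14. Keto ester 12 is persilylated (Me3SiCl/Et3N, then LiN(iPr)2/Me3SiCl) to tert-butyl-derived 1-tert-butoxy-2-[(2E)-3,7-dimethyl-7-(trimethylsilyloxy)oct-2-en-1-yl]-1,3,5-tris(trimethylsilyloxy)hexa-1,3,5-triene F3. Its terminal carbon is added to aldehyde 2 in a Ti(OiPr)4/BINOL-catalysed vinylogous Mukaiyama aldol reaction with the same Si-face control. Work-up with 1 M HCl gives 14 directly. This bypasses 4 and the strongly basic coupling.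

Step 2 (enantioselectivity on an electron-rich, bulky aldehyde). The fallback sets out from 2 and comes back at 14. Aldehyde 2 is homologated with ethyl diazoacetate (SnCl2 cat., CH2Cl2, Roskamp reaction) to ethyl 3-{3,4-bis[(tert-butyldimethylsilyl)oxy]phenyl}-3-oxopropanoate F1. Noyori hydrogenation (RuCl2[BINAP] of the handedness needed for the S alcohol, H2, EtOH) gives ethyl (3S)-3-{3,4-bis[(tert-butyldimethylsilyl)oxy]phenyl}-3-hydroxypropanoate F2. F2, as its lithium alkoxide (one equivalent of LiN(SiMe3)2), takes the place of 4 in step 7 and gives 14 after work-up; there is no silyl ether to remove.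

**Further compounds**

F1 | step 2 | ethyl 3-{3,4-bis[(tert-butyldimethylsilyl)oxy]phenyl}-3-oxopropanoate | CCOC(=O)CC(=O)c1ccc(O[Si](C)(C)C(C)(C)C)c(O[Si](C)(C)C(C)(C)C)c1
F2 | step 2 | ethyl (3S)-3-{3,4-bis[(tert-butyldimethylsilyl)oxy]phenyl}-3-hydroxypropanoate | CCOC(=O)C[C@H](O)c1ccc(O[Si](C)(C)C(C)(C)C)c(O[Si](C)(C)C(C)(C)C)c1
F3 | step 7 | 1-tert-butoxy-2-[(2E)-3,7-dimethyl-7-(trimethylsilyloxy)oct-2-en-1-yl]-1,3,5-tris(trimethylsilyloxy)hexa-1,3,5-triene (enol ether geometries undefined) | C=C(O[Si](C)(C)C)C=C(O[Si](C)(C)C)C(C/C=C(\C)CCCC(C)(C)O[Si](C)(C)C)=C(O[Si](C)(C)C)OC(C)(C)C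
F0 | step 8 | none | none
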